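**Strategy.** Ring A is disconnected at C5–C4a and C8–C8a. Its C5–C6(O)–C7–C8(O) edge is a 3-oxybutenoate whose methyl carbon becomes C5 and whose ester carbon becomes C8, whereas C8a, C4a, C4, C3, O2 and C1 are the intact ring of a 6-pentyl-2-pyranone carrying a leaving group at the future C4a. A single Michael–Dieckmann–aromatisation cascade therefore builds ring A onto the preformed lactone and delivers O6 as a benzyl ether and O8 as a free phenol. The precursors are 4-methoxy-6-pentyl-2H-pyran-2-one and the lithium dienolate of methyl (E)-3-(benzyloxy)but-2-enoate. Ring B is then grown on O8 from a bromocyclohexenone and aromatised.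

Key step: step 3

Assumption: the target has no stereocentre, so the sp3 centres of the transient key-step intermediates and of the ring B cyclohexenone intermediates are carried as racemates or diastereomer mixtures, since aromatisation erases them; LiN(i-Pr)2 is taken as a commercial solution.

**Step 1**
Reactants: 1 4-methoxy-6-methyl-2H-pyran-2-one; 2 1-iodobutane
Product: 4 4-methoxy-6-pentyl-2H-pyran-2-one, via lithium pyranone dienolate 3 (not isolated)
Conditions: LiN(i-Pr)2 (1.05 equiv), THF, −78 °C; then DMPU, 2 (1.2 equiv), −78 → −20 °C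
Reagents that add atoms: none
Why: Kinetic deprotonation of the C6 methyl group gives the extended lactone enolate 3, which the primary iodide alkylates at the exocyclic carbon in a lateral lithiation–SN2 alkylation that is established for 4-methoxy-6-methyl-2-pyranone.

**Step 2**
Reactants: 5 methyl (E)-3-methoxybut-2-enoate (1.5 equiv); 6 benzyl alcohol
Product: 7 methyl (E)-3-(benzyloxy)but-2-enoate
Conditions: TsOH·H2O (2 mol%), toluene, 110 °C, MeOH distilled off
Reagents that add atoms: none
Why: Acid-catalysed enol ether exchange (transetherification through the mixed ketal) is driven by removal of methanol, should outpace transesterification of the deactivated vinylogous carbonate ester, and should settle on the E isomer in which the methyl group lies cis to the ester.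

**Step 3**
Reactants: 7 methyl (E)-3-(benzyloxy)but-2-enoate; 4 4-methoxy-6-pentyl-2H-pyran-2-one
Product: 11 6-(benzyloxy)-8-hydroxy-3-pentyl-1H-isochromen-1-one, via lithium dienolate 8 (not isolated), via Michael adduct enolate 9 (not isolated), via methoxy diketone 10 (not isolated)
Conditions: 7 (2.2 equiv), LiN(i-Pr)2 (2.1 equiv), THF, −78 °C; then 4 (1.0 equiv), −78 °C → rt; aq. NH4Cl
Reagents that add atoms: none
Why: Proposed new method: γ-deprotonation of E enol ether 7 (methyl cis to the ester) gives the s-cis lithium dienolate 8, whose γ-carbon should add in conjugate fashion to C4 of pyranone 4 (bond C5–C4a) to give lactone enolate 9; C3 of 9 then attacks the crotonate ester in a 6-(enolexo)-exo-trig Dieckmann closure (bond C8a–C8) to give 10. Expulsion of methoxide from C4a by the doubly activated C8a enolate and tautomerisation of the resulting dienone make ring A aromatic, so the lactone carbonyl and ring oxygen of 4 end up as C1 and O2 of the isocoumarin, the enol ether oxygen as O6 and the ester carbonyl oxygen as the hydrogen-bonded C8 phenol. The closest known reaction type is the Staunton–Weinreb annulation of ortho-toluate anions with 4-methoxy-2-pyranones, which runs through the same Michael addition, Dieckmann closure and loss of methanol; replacing the toluate by an acyclic 3-alkoxy dienolate is the part without precedent. No stereocentre remains in 11, the sp3 centres of 9 and 10 being destroyed by aromatisation. The step needs γ- instead of α-reactivity of 8 and attack at C4 instead of C2 or C6 of 4: C4 is the vinylogous carbonate carbon bearing the nucleofuge, α- or carbonyl adducts can revert whereas only the γ/C4 adduct is removed irreversibly by cyclisation and aromatisation, and the cis disposition of ester and new methylene inherited from 7 keeps the ester within reach of C3. The extra equivalent of 8 serves as base for the acidic C8a–H and the phenol that are formed.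

**Step 4**
Reactants: 12 5-pentylcyclohexane-1,3-dione
Product: 13 3-methoxy-5-pentylcyclohex-2-en-1-one (racemic)
Conditions: MeOH, TsOH·H2O (cat.), 3 Å molecular sieves, 65 °C
Reagents that add atoms: methanol (CO)
Why: Acid-catalysed O-alkylation of the enol of a cyclic 1,3-dione (vinylogous Fischer esterification) gives the mono enol ether, and the symmetry of 12 allows only one constitutional isomer.

**Step 5**
Reactants: 13 3-methoxy-5-pentylcyclohex-2-en-1-one
Product: 16 6-bromo-3-methoxy-5-pentylcyclohex-2-en-1-one (racemic; trans expected as the major diastereomer), via lithium enolate 14 (not isolated), via silyl dienol ether 15 (not isolated)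
Conditions: LiN(i-Pr)2, THF, −78 °C; TMSCl; then NBS, THF, −78 → 0 °C
Reagents that add atoms: N-bromosuccinimide (O=C1CCC(=O)N1Br)
Why: Stork–Danheiser kinetic deprotonation of the vinylogous ester takes place at C6 and not at C4, O-silylation fixes the cross-conjugated enolate, and electrophilic bromination of the silyloxydiene by NBS occurs at its terminal carbon C6, which gives the most delocalised oxocarbenium ion; the configuration at C5 and C6 does not matter because both centres vanish in step 7.

**Step 6**
Reactants: 11 6-(benzyloxy)-8-hydroxy-3-pentyl-1H-isochromen-1-one; 16 6-bromo-3-methoxy-5-pentylcyclohex-2-en-1-one (1.5 equiv)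
Product: 17 6-(benzyloxy)-8-[(4-methoxy-2-oxo-6-pentylcyclohex-3-en-1-yl)oxy]-3-pentyl-1H-isochromen-1-one (mixture of racemic diastereomers)
Conditions: Cs2CO3, DMF, 0 °C → rt
Reagents that add atoms: none
Why: Williamson-type SN2 displacement of a carbonyl-activated secondary bromide by the caesium phenoxide of O8, the only acidic hydroxyl in 11, in a dipolar aprotic solvent at low temperature, where substitution next to a ketone should outrun dehydrobromination.

**Step 7**
Reactants: 17 6-(benzyloxy)-8-[(4-methoxy-2-oxo-6-pentylcyclohex-3-en-1-yl)oxy]-3-pentyl-1H-isochromen-1-one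
Product: 18 6-(benzyloxy)-8-(2-hydroxy-4-methoxy-6-pentylphenoxy)-3-pentyl-1H-isochromen-1-one
Conditions: DDQ (1.2 equiv), TsOH·H2O (cat.), 1,4-dioxane, 80 °C
Reagents that add atoms: none
Why: DDQ dehydrogenation of a cyclohexenone, in which acid-promoted dienol formation makes the 3-methoxy dienol a good hydride donor at C5 and proton loss from C6 then gives the ring B phenol (hydroxyl, aryloxy and pentyl on adjacent carbons, methoxy para to the ether oxygen), while the benzyl aryl ether and the isocoumarin should be inert to the quinone.

**Step 8**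
Reactants: 18 6-(benzyloxy)-8-(2-hydroxy-4-methoxy-6-pentylphenoxy)-3-pentyl-1H-isochromen-1-one
Product: 19 6-hydroxy-8-(2-hydroxy-4-methoxy-6-pentylphenoxy)-3-pentyl-1H-isochromen-1-one
Conditions: H2 (1 atm), 10% Pd/C, EtOAc, rt, stopped after one equivalent of H2
Reagents that add atoms: none
Why: Catalytic hydrogenolysis of a benzyl aryl ether is much faster at atmospheric pressure than reduction of the C3–C4 enol-lactone double bond of the isocoumarin, and the diaryl ether, methyl ether and lactone should not react, so the C6 phenol of the target is released.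

**Compound list**
1 | 4-methoxy-6-methyl-2H-pyran-2-one | Cc1cc(OC)cc(=O)o1 | starting material
2 | 1-iodobutane | CCCCI | starting material
3 | lithium 4-methoxy-6-methylidene-6H-pyran-2-olate (not isolated) | [Li+].[O-]C1=CC(OC)=CC(=C)O1 | intermediate
4 | 4-methoxy-6-pentyl-2H-pyran-2-one | CCCCCc1cc(OC)cc(=O)o1 | intermediate
5 | methyl (E)-3-methoxybut-2-enoate | COC(=O)/C=C(\C)OC | starting material
6 | benzyl alcohol | OCc1ccccc1 | starting material
7 | methyl (E)-3-(benzyloxy)but-2-enoate | COC(=O)/C=C(\C)OCc1ccccc1 | intermediate
8 | lithium 3-(benzyloxy)-1-methoxybuta-1,3-dien-1-olate (not isolated) | [Li+].[O-]C(OC)=CC(=C)OCc1ccccc1 | intermediate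
9 | lithium 4-[(E)-2-(benzyloxy)-4-methoxy-4-oxobut-2-en-1-yl]-4-methoxy-6-pentyl-4H-pyran-2-olate (racemic, not isolated) | [Li+].[O-]C1=CC(OC)(C/C(OCc2ccccc2)=C\C(=O)OC)C=C(CCCCC)O1 | intermediate
10 | 6-(benzyloxy)-4a-methoxy-3-pentyl-4a,5-dihydro-1H-isochromene-1,8(8aH)-dione (racemic, relative configuration undefined, not isolated) | CCCCCC1=CC2(OC)CC(OCc3ccccc3)=CC(=O)C2C(=O)O1 | intermediate
11 | 6-(benzyloxy)-8-hydroxy-3-pentyl-1H-isochromen-1-one | CCCCCc1cc2cc(OCc3ccccc3)cc(O)c2c(=O)o1 | intermediate
12 | 5-pentylcyclohexane-1,3-dione | CCCCCC1CC(=O)CC(=O)C1 | starting material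
13 | 3-methoxy-5-pentylcyclohex-2-en-1-one (racemic) | CCCCCC1CC(=O)C=C(OC)C1 | intermediate
14 | lithium 5-methoxy-3-pentylcyclohexa-1,5-dien-1-olate (racemic, not isolated) | [Li+].[O-]C1=CC(CCCCC)CC(OC)=C1 | intermediate
15 | [(5-methoxy-3-pentylcyclohexa-1,5-dien-1-yl)oxy]trimethylsilane (racemic, not isolated) | CCCCCC1C=C(O[Si](C)(C)C)C=C(OC)C1 | intermediate
16 | 6-bromo-3-methoxy-5-pentylcyclohex-2-en-1-one (racemic, trans expected as major diastereomer, used as the mixture) | CCCCCC1CC(OC)=CC(=O)C1Br | intermediate
17 | 6-(benzyloxy)-8-[(4-methoxy-2-oxo-6-pentylcyclohex-3-en-1-yl)oxy]-3-pentyl-1H-isochromen-1-one (mixture of racemic diastereomers) | CCCCCc1cc2cc(OCc3ccccc3)cc(OC3C(=O)C=C(OC)CC3CCCCC)c2c(=O)o1 | intermediate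
18 | 6-(benzyloxy)-8-(2-hydroxy-4-methoxy-6-pentylphenoxy)-3-pentyl-1H-isochromen-1-one | CCCCCc1cc2cc(OCc3ccccc3)cc(Oc3c(O)cc(OC)cc3CCCCC)c2c(=O)o1 | intermediate
19 | 6-hydroxy-8-(2-hydroxy-4-methoxy-6-pentylphenoxy)-3-pentyl-1H-isochromen-1-one | CCCCCc1cc2cc(O)cc(Oc3c(O)cc(OC)cc3CCCCC)c2c(=O)o1 | target

**Step count.** Total: 8 steps. Longest linear sequence: 5 steps (for example 5 → 7 → 11 → 17 → 18 → 19).

**Steps most likely to fail**

1. Step 3 (proposed new method).
   - What may go wrong: proton transfer from the acidic side-chain methylene of the pyranone to the dienolate may quench the donor without C–C bond formation. The dienolate may react through its α-carbon or at the lactone carbonyl and open the ring. The Michael adduct may also fail to close onto the poorly electrophilic ester.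
   - Fallback (known chemistry): it sets out from benzyl alcohol 6, with commercial methyl 2,4-dimethoxy-6-methylbenzoate as the ring A source, and returns to the route at 11. The toluate is laterally lithiated (LiN(i-Pr)2, THF, −78 °C) and C-acylated with N-methoxy-N-methylhexanamide to give methyl 2,4-dimethoxy-6-(2-oxoheptyl)benzoate F1. NaH in THF closes the enol lactone to 6,8-dimethoxy-3-pentyl-1H-isochromen-1-one F2. BBr3 (CH2Cl2, −78 °C → rt) cleaves both methyl ethers to 6,8-dihydroxy-3-pentyl-1H-isochromen-1-one F3. Mitsunobu etherification with 6 (PPh3, DIAD, THF, 0 °C) should then benzylate only the non-chelated C6 hydroxyl and give 11.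

2. Step 6.
   - What may go wrong: base-induced dehydrobromination of the bromoketone, followed by its tautomerisation to a phenol, may outpace substitution by the hindered, weakly nucleophilic peri-carbonyl phenoxide. C-alkylation at C7 of ring A is a second possible diversion.
   - Fallback: it sets out from enol ether 13 and returns at 17, replacing the SN2 reaction by a carbenoid O–H insertion. The kinetic enolate of 13 (LiN(SiMe3)2, THF, −78 °C) is C-acylated with 2,2,2-trifluoroethyl trifluoroacetate to 3-methoxy-5-pentyl-6-(trifluoroacetyl)cyclohex-2-en-1-one F4. Detrifluoroacetylative diazo transfer (MsN3, Et3N, H2O, MeCN) gives 6-diazo-3-methoxy-5-pentylcyclohex-2-en-1-one F5. Slow addition of F5 to phenol 11 and Rh2(OAc)4 (cat.) in CH2Cl2 should insert the carbenoid into the O8–H bond and give 17.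

3. Step 7.
   - What may go wrong: dehydrogenation may stall at partial conversion, the electron-rich ring B phenol may be over-oxidised by the quinone, or the acid may cause loss of the aryloxy group.
   - Fallback: it sets out from 17 and returns at 18, replacing hydride abstraction by a Saegusa–Ito oxidation. Kinetic enolisation and silylation (LiN(SiMe3)2, TMSCl, THF, −78 °C) give 6-(benzyloxy)-8-{[4-methoxy-6-pentyl-2-(trimethylsilyloxy)cyclohexa-1,3-dien-1-yl]oxy}-3-pentyl-1H-isochromen-1-one F6. Pd(OAc)2 in MeCN at rt should convert F6 into the cross-conjugated dienone, which tautomerises to 18 on work-up.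

**Further compounds**
F1 | step 3 | methyl 2,4-dimethoxy-6-(2-oxoheptyl)benzoate | CCCCCC(=O)Cc1cc(OC)cc(OC)c1C(=O)OC
F2 | step 3 | 6,8-dimethoxy-3-pentyl-1H-isochromen-1-one | CCCCCc1cc2cc(OC)cc(OC)c2c(=O)o1
F3 | step 3 | 6,8-dihydroxy-3-pentyl-1H-isochromen-1-one | CCCCCc1cc2cc(O)cc(O)c2c(=O)o1
F4 | step 6 | 3-methoxy-5-pentyl-6-(trifluoroacetyl)cyclohex-2-en-1-one | CCCCCC1CC(OC)=CC(=O)C1C(=O)C(F)(F)F
F5 | step 6 | 6-diazo-3-methoxy-5-pentylcyclohex-2-en-1-one | CCCCCC1CC(OC)=CC(=O)C1=[N+]=[N-]
F6 | step 7 | 6-(benzyloxy)-8-{[4-methoxy-6-pentyl-2-(trimethylsilyloxy)cyclohexa-1,3-dien-1-yl]oxy}-3-pentyl-1H-isochromen-1-one | CCCCCc1cc2cc(OCc3ccccc3)cc(OC3=C(O[Si](C)(C)C)C=C(OC)CC3CCCCC)c2c(=O)o1
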